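**Retrosynthetic overview**
1. Target ⇒ cleave the C15 silyl-ethyl ester and the C2–O ester: a 2α-hydroxy-labd-7-enoate plus (2S,3R)-3-angeloyloxy-2-hydroxy-2-methylbutanoic acid (from (2R,3R)-butane-2,3-diol by chelation-controlled Grignard addition).
2. 2α-Alcohol ⇒ 2-ketone ⇒ one acid-triggered cascade on a 2,3,4-trisubstituted pinene: cyclobutane opening unveils ring B with the C7=C8 alkene, ring A then closes (C3–C4) onto a ketal-derived enol ether, and C9–H is set in the same step.
3. Pinene ⇒ enol triflate + MeMgBr (C17) ⇒ Me2CuLi conjugate addition (C10, anti to the CMe2 bridge) to an α-alkylated verbenone.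
4. α-Alkyl verbenone ⇒ C9–C11 bond by nickel-electrocatalytic decarboxylative alkenylation of an α-iodoenone (from (1S)-(−)-verbenone, γ-homologated with trimethyl orthoacetate) with the N-hydroxyphthalimide ester of an (R)-citronellic acid half-ester.
5. Ring order: ring B is bought as the six-membered ring of verbenone (C5), ring A is formed last; stereocontrol relays C5 → C10 → C9 → C2, while C13 and the acyl stereocenters come from the pool.

Assumption: the SMILES is read literally as a 5,10-cis-fused (2S,5R,9R,10S,13R)-labd-7-ene (labdane numbering used throughout) carrying a (2S,3R)-diol ester whose 3-O-acyl group is the Z (angelate) enoate.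

**Side chain (steps 1–3)**

Step 1
Reactants: 1 (R)-citronellic acid
Product: 2 2-(trimethylsilyl)ethyl (3R)-3,7-dimethyloct-6-enoate
Conditions: Me3SiCH2CH2OH, DCC, DMAP (cat.), CH2Cl2, 0 °C → rt
Reagents that add atoms: 2-(trimethylsilyl)ethanol, C[Si](C)(C)CCO
Why: Steglich esterification masks C15 as a fluoride-cleavable ester that tolerates every later step, and the bought C13 stereocenter is not touched.

Step 2
Reactants: 2 2-(trimethylsilyl)ethyl (3R)-3,7-dimethyloct-6-enoate
Product: 3 (4R)-4-methyl-6-oxo-6-[2-(trimethylsilyl)ethoxy]hexanoic acid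
Conditions: RuCl3·xH2O (2 mol%), NaIO4 (4 equiv), EtOAc/MeCN/H2O, rt
Reagents that add atoms: sodium periodate, [Na+].[O-]I(=O)(=O)=O; water, O
Why: Ruthenium tetroxide oxidative cleavage (Sharpless conditions) turns the trisubstituted alkene directly into the acid whose decarboxylation will give the C11 radical, with C13 remote and untouched.

Step 3
Reactants: 3 (4R)-4-methyl-6-oxo-6-[2-(trimethylsilyl)ethoxy]hexanoic acid
Product: 4 6-(1,3-dioxoisoindolin-2-yl) 1-[2-(trimethylsilyl)ethyl] (3R)-3-methylhexanedioate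
Conditions: N-hydroxyphthalimide, DIC, DMAP (cat.), CH2Cl2, rt
Reagents that add atoms: N-hydroxyphthalimide, O=C1c2ccccc2C(=O)N1O
Why: Carbodiimide esterification gives the redox-active ester needed for reductive decarboxylation, with no stereocenter involved.

**Acyl fragment (steps 4–9)**

Step 4
Reactants: 5 (2R,3R)-butane-2,3-diol
Product: 6 (2R,3R)-3-[(4-methoxybenzyl)oxy]butan-2-ol
Conditions: NaH (1.0 equiv), 4-MeOC6H4CH2Cl (1.0 equiv), Bu4NI (cat.), THF/DMF, 0 °C → rt
Reagents that add atoms: 4-methoxybenzyl chloride, COc1ccc(CCl)cc1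
Why: Williamson mono-etherification of a C2-symmetric diol gives one mono-ether whichever hydroxyl reacts, and both stereocenters are bought.

Step 5
Reactants: 6 (2R,3R)-3-[(4-methoxybenzyl)oxy]butan-2-ol
Product: 7 (3R)-3-[(4-methoxybenzyl)oxy]butan-2-one
Conditions: Dess–Martin periodinane, NaHCO3, CH2Cl2, 0 °C → rt
Reagents that add atoms: none
Why: Buffered Dess–Martin oxidation gives the α-alkoxy ketone without epimerising the remaining stereocenter (the future C3 of the acyl unit).

Step 6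
Reactants: 7 (3R)-3-[(4-methoxybenzyl)oxy]butan-2-one
Product: 8 (2R,3R)-2-[(4-methoxybenzyl)oxy]-3,5-dimethylhex-4-en-3-ol
Conditions: Me2C=CHMgBr, MgBr2·OEt2, CH2Cl2/THF, −78 °C
Reagents that add atoms: (2-methylprop-1-en-1-yl)magnesium bromide, CC(C)=C[Mg]Br
Why: Cram-chelate-controlled Grignard addition (magnesium bridging the ketone and ether oxygens, attack opposite the methyl of the bought stereocenter) sets the tertiary carbinol that becomes the (2S) centre of the acid.

Step 7
Reactants: 8 (2R,3R)-2-[(4-methoxybenzyl)oxy]-3,5-dimethylhex-4-en-3-ol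
Product: 9 (2R,3R)-3,5-dimethylhex-4-ene-2,3-diol
Conditions: DDQ, CH2Cl2/pH 7 buffer (10:1), 0 °C
Reagents that add atoms: none
Why: Oxidative cleavage of the 4-methoxybenzyl ether by DDQ frees the secondary hydroxyl without affecting the tertiary allylic alcohol or either stereocenter.

Step 8
Reactants: 9 (2R,3R)-3,5-dimethylhex-4-ene-2,3-diol; 10 angelic acid
Product: 12 (2R,3R)-3-hydroxy-3,5-dimethylhex-4-en-2-yl (2Z)-2-methylbut-2-enoate, via mixed anhydride 11 (not isolated)
Conditions: 10, 2,4,6-Cl3C6H2COCl, Et3N, toluene, rt; then 9, DMAP (cat.), toluene, 80 °C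
Reagents that add atoms: none
Why: Yamaguchi esterification acylates only the secondary hydroxyl (the tertiary one is too hindered) under conditions established to keep the Z geometry of angelates.

Step 9
Reactants: 12 (2R,3R)-3-hydroxy-3,5-dimethylhex-4-en-2-yl (2Z)-2-methylbut-2-enoate
Product: 14 (2S,3R)-2-hydroxy-2-methyl-3-{[(2Z)-2-methylbut-2-enoyl]oxy}butanoic acid, via aldehyde 13 (not isolated)
Conditions: O3 (titrated, ca. 1.0 equiv), CH2Cl2/MeOH, −78 °C; Me2S; then NaClO2, NaH2PO4, 2-methyl-2-butene, t-BuOH/H2O, 0 °C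
Reagents that add atoms: ozone, [O-][O+]=O; sodium chlorite, [Na+].[O-]Cl=O
Why: Ozonolysis is selective for the electron-rich trisubstituted alkene over the conjugated angelate, and Pinnick oxidation of the non-epimerisable α-hydroxy aldehyde gives the acid with both stereocenters intact.

**Core and endgame (steps 10–18)**

Step 10
Reactants: 15 (1S,5S)-(−)-verbenone
Product: 17 (1S,5R)-4-(2,2-dimethoxypropyl)-6,6-dimethylbicyclo[3.1.1]hept-3-en-2-one, via silyl dienol ether 16 (not isolated)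
Conditions: TMSOTf (1.2 equiv), Et3N (1.1 equiv), CH2Cl2, 0 °C; then MeC(OMe)3, −78 → −20 °C
Reagents that add atoms: trimethyl orthoacetate, CC(OC)(OC)OC
Why: Soft enolisation can only give the γ-dienol ether (the α′ position is a bridgehead), and a vinylogous Mukaiyama reaction with the orthoester-derived dialkoxycarbenium ion at the terminal carbon installs C2 and C3 as a masked acetonyl group while C5 (bought) is untouched.

Step 11
Reactants: 17 (1S,5R)-4-(2,2-dimethoxypropyl)-6,6-dimethylbicyclo[3.1.1]hept-3-en-2-one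
Product: 18 (1S,5R)-4-(2,2-dimethoxypropyl)-3-iodo-6,6-dimethylbicyclo[3.1.1]hept-3-en-2-one
Conditions: I2, pyridine, DMAP (cat.), CH2Cl2, rt, dark
Reagents that add atoms: iodine, II
Why: Base-mediated α-iodination of the enone (I2/pyridine) places the halide on C9 under non-cationic conditions that spare the ketal and the cyclobutane.

Step 12
Reactants: 18 (1S,5R)-4-(2,2-dimethoxypropyl)-3-iodo-6,6-dimethylbicyclo[3.1.1]hept-3-en-2-one; 4 6-(1,3-dioxoisoindolin-2-yl) 1-[2-(trimethylsilyl)ethyl] (3R)-3-methylhexanedioate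
Product: 19 2-(trimethylsilyl)ethyl (3R)-5-[(1S,5R)-4-(2,2-dimethoxypropyl)-6,6-dimethyl-2-oxobicyclo[3.1.1]hept-3-en-3-yl]-3-methylpentanoate
Conditions: NiCl2·6H2O (20 mol%), 2,2′-bipyridine (24 mol%), AgNO3 (30 mol%), DMF, Mg anode/RVC cathode, undivided cell, constant current (ca. 2.5 F/mol), rt
Reagents that add atoms: none
Why: Nickel-electrocatalytic decarboxylative alkenylation (cathodically generated low-valent nickel inserts into the vinyl iodide and captures the primary C11 radical released from the redox-active ester) forges the C9–C11 bond that joins the two pool-derived halves, with C13 two carbons from the radical centre and therefore retained.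

Step 13
Reactants: 19 2-(trimethylsilyl)ethyl (3R)-5-[(1S,5R)-4-(2,2-dimethoxypropyl)-6,6-dimethyl-2-oxobicyclo[3.1.1]hept-3-en-3-yl]-3-methylpentanoate
Product: 21 2-(trimethylsilyl)ethyl (3R)-5-[(1S,4S,5R)-4-(2,2-dimethoxypropyl)-4,6,6-trimethyl-2-{[(trifluoromethyl)sulfonyl]oxy}bicyclo[3.1.1]hept-2-en-3-yl]-3-methylpentanoate, via lithium enolate 20 (not isolated)
Conditions: Me2CuLi (3 equiv), Et2O/THF, −40 → 0 °C; then PhNTf2, DMPU, 0 °C → rt
Reagents that add atoms: lithium dimethylcuprate, [Li+].C[Cu-]C; N-phenylbis(trifluoromethanesulfonimide), O=S(=O)(N(c1ccccc1)S(=O)(=O)C(F)(F)F)C(F)(F)F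
Why: Cuprate 1,4-addition occurs on the face opposite the CMe2 bridge as with verbenone itself, which sets C10 (S, methyl cis to H5) and pushes the ketal arm syn to the bridge, and the enolate, which can only form toward C9, is trapped as the enol triflate.

Step 14
Reactants: 21 2-(trimethylsilyl)ethyl (3R)-5-[(1S,4S,5R)-4-(2,2-dimethoxypropyl)-4,6,6-trimethyl-2-{[(trifluoromethyl)sulfonyl]oxy}bicyclo[3.1.1]hept-2-en-3-yl]-3-methylpentanoate
Product: 22 2-(trimethylsilyl)ethyl (3R)-5-[(1S,4S,5R)-4-(2,2-dimethoxypropyl)-2,4,6,6-tetramethylbicyclo[3.1.1]hept-2-en-3-yl]-3-methylpentanoate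
Conditions: MeMgBr, Fe(acac)3 (5 mol%), THF/NMP, −30 °C
Reagents that add atoms: methylmagnesium bromide, C[Mg]Br
Why: Iron-catalysed Kumada-type coupling of the hindered enol triflate with the small methyl Grignard is fast at low temperature and tolerates ester and ketal, installing C17 on a pinene-type tetrasubstituted alkene.

Step 15
Reactants: 22 2-(trimethylsilyl)ethyl (3R)-5-[(1S,4S,5R)-4-(2,2-dimethoxypropyl)-2,4,6,6-tetramethylbicyclo[3.1.1]hept-2-en-3-yl]-3-methylpentanoate
Product: 24 2-(trimethylsilyl)ethyl (5R,9R,10S,13R)-2-oxolabd-7-en-15-oate, via enol ether 23 (not isolated)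
Conditions: Tf2NH (10 mol%), (CF3)2CHOH/CH2Cl2 (1:4), −40 → −20 °C; then H2O
Reagents that add atoms: water, O
Why: Proposed new method: the acid converts the ketal into its 2-methoxyallyl enol ether and protonates the tetrasubstituted alkene at C9 from the face opposite the CMe2 bridge (setting C9 as R), the resulting tertiary cyclobutylcarbinyl C8 cation relieves strain by cleaving the C7–C4 bond to give the C7=C8 alkene and a Me2C+ centre on C5 that is held cis to the enol ether arm on C10, 6-endo Prins/Mukaiyama-type capture at C3 closes ring A as the cis-fused decalin and hydrolysis of the oxocarbenium ion gives the C2 ketone; the closest known reaction types are the acid-promoted α-pinene to α-terpinyl cation ring opening and cation–olefin annulations terminated by enol derivatives.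

Step 16
Reactants: 24 2-(trimethylsilyl)ethyl (5R,9R,10S,13R)-2-oxolabd-7-en-15-oate
Product: 25 2-(trimethylsilyl)ethyl (2S,5R,9R,10S,13R)-2-hydroxylabd-7-en-15-oate
Conditions: SmI2 (2.5 equiv), H2O (50 equiv), THF, 0 °C
Reagents that add atoms: none
Why: Single-electron (ketyl) reduction, like dissolving-metal reduction, gives the more stable equatorial 2α-alcohol, whereas hydride reagents would be forced by the syn-axial C10 and C4 methyls to attack equatorially and give the axial 2β epimer.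

Step 17
Reactants: 25 2-(trimethylsilyl)ethyl (2S,5R,9R,10S,13R)-2-hydroxylabd-7-en-15-oate; 14 (2S,3R)-2-hydroxy-2-methyl-3-{[(2Z)-2-methylbut-2-enoyl]oxy}butanoic acid
Product: 26 2-(trimethylsilyl)ethyl (2S,5R,9R,10S,13R)-2-{[(2S,3R)-2-hydroxy-2-methyl-3-{[(2Z)-2-methylbut-2-enoyl]oxy}butanoyl]oxy}labd-7-en-15-oate
Conditions: DIC, DMAP (cat.), CH2Cl2, 0 °C → rt
Reagents that add atoms: none
Why: Steglich esterification of the unhindered equatorial alcohol proceeds with retention at C2, the tertiary α-hydroxyl of the acid being too hindered to compete.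

Step 18
Reactants: 26 2-(trimethylsilyl)ethyl (2S,5R,9R,10S,13R)-2-{[(2S,3R)-2-hydroxy-2-methyl-3-{[(2Z)-2-methylbut-2-enoyl]oxy}butanoyl]oxy}labd-7-en-15-oate
Product: 27 CNP0253965.1 (target acid)
Conditions: Bu4NF, AcOH (1:1), THF, 0 °C → rt
Reagents that add atoms: none
Why: Fluoride-induced β-silyl fragmentation of the 2-(trimethylsilyl)ethyl ester frees C15 under buffered, non-hydrolytic conditions that leave the angelate, the hindered hydroxy ester and the C7=C8 alkene unchanged.

**Compound list**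
1 | (R)-citronellic acid | C[C@H](CCC=C(C)C)CC(=O)O | starting material
2 | 2-(trimethylsilyl)ethyl (3R)-3,7-dimethyloct-6-enoate | C[C@H](CCC=C(C)C)CC(=O)OCC[Si](C)(C)C | intermediate
3 | (4R)-4-methyl-6-oxo-6-[2-(trimethylsilyl)ethoxy]hexanoic acid | C[C@H](CCC(=O)O)CC(=O)OCC[Si](C)(C)C | intermediate
4 | 6-(1,3-dioxoisoindolin-2-yl) 1-[2-(trimethylsilyl)ethyl] (3R)-3-methylhexanedioate | C[C@H](CCC(=O)ON1C(=O)c2ccccc2C1=O)CC(=O)OCC[Si](C)(C)C | intermediate
5 | (2R,3R)-butane-2,3-diol | C[C@@H](O)[C@@H](C)O | starting material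
6 | (2R,3R)-3-[(4-methoxybenzyl)oxy]butan-2-ol | C[C@@H](O)[C@@H](C)OCc1ccc(OC)cc1 | intermediate
7 | (3R)-3-[(4-methoxybenzyl)oxy]butan-2-one | CC(=O)[C@@H](C)OCc1ccc(OC)cc1 | intermediate
8 | (2R,3R)-2-[(4-methoxybenzyl)oxy]-3,5-dimethylhex-4-en-3-ol | COc1ccc(CO[C@H](C)[C@](C)(O)C=C(C)C)cc1 | intermediate
9 | (2R,3R)-3,5-dimethylhex-4-ene-2,3-diol | O[C@H](C)[C@](C)(O)C=C(C)C | intermediate
10 | angelic acid, (2Z)-2-methylbut-2-enoic acid | C/C=C(/C)C(=O)O | starting material
11 | angelic 2,4,6-trichlorobenzoic anhydride | C/C=C(/C)C(=O)OC(=O)c1c(Cl)cc(Cl)cc1Cl | intermediate (not isolated)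
12 | (2R,3R)-3-hydroxy-3,5-dimethylhex-4-en-2-yl (2Z)-2-methylbut-2-enoate | C/C=C(/C)C(=O)O[C@H](C)[C@](C)(O)C=C(C)C | intermediate
13 | (2R,3S)-3-hydroxy-3-methyl-4-oxobutan-2-yl (2Z)-2-methylbut-2-enoate | C/C=C(/C)C(=O)O[C@H](C)[C@](C)(O)C=O | intermediate (not isolated)
14 | (2S,3R)-2-hydroxy-2-methyl-3-{[(2Z)-2-methylbut-2-enoyl]oxy}butanoic acid | C/C=C(/C)C(=O)O[C@H](C)[C@](C)(O)C(=O)O | intermediate
15 | (1S,5S)-(−)-verbenone, of high enantiomeric purity | CC1=CC(=O)[C@H]2C[C@@H]1C2(C)C | starting material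
16 | {[(1S,5R)-6,6-dimethyl-4-methylidenebicyclo[3.1.1]hept-2-en-2-yl]oxy}trimethylsilane | C=C1C=C(O[Si](C)(C)C)[C@H]2C[C@@H]1C2(C)C | intermediate (not isolated)
17 | (1S,5R)-4-(2,2-dimethoxypropyl)-6,6-dimethylbicyclo[3.1.1]hept-3-en-2-one | COC(C)(OC)CC1=CC(=O)[C@H]2C[C@@H]1C2(C)C | intermediate
18 | (1S,5R)-4-(2,2-dimethoxypropyl)-3-iodo-6,6-dimethylbicyclo[3.1.1]hept-3-en-2-one | COC(C)(OC)CC1=C(I)C(=O)[C@H]2C[C@@H]1C2(C)C | intermediate
19 | 2-(trimethylsilyl)ethyl (3R)-5-[(1S,5R)-4-(2,2-dimethoxypropyl)-6,6-dimethyl-2-oxobicyclo[3.1.1]hept-3-en-3-yl]-3-methylpentanoate | COC(C)(OC)CC1=C(CC[C@@H](C)CC(=O)OCC[Si](C)(C)C)C(=O)[C@H]2C[C@@H]1C2(C)C | intermediate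
20 | lithium enolate of the C10-methylated ketone (methyl anti to the CMe2 bridge) | COC(C)(OC)C[C@]1(C)C(CC[C@@H](C)CC(=O)OCC[Si](C)(C)C)=C([O-])[C@H]2C[C@@H]1C2(C)C.[Li+] | intermediate (not isolated)
21 | 2-(trimethylsilyl)ethyl (3R)-5-[(1S,4S,5R)-4-(2,2-dimethoxypropyl)-4,6,6-trimethyl-2-{[(trifluoromethyl)sulfonyl]oxy}bicyclo[3.1.1]hept-2-en-3-yl]-3-methylpentanoate | COC(C)(OC)C[C@]1(C)C(CC[C@@H](C)CC(=O)OCC[Si](C)(C)C)=C(OS(=O)(=O)C(F)(F)F)[C@H]2C[C@@H]1C2(C)C | intermediate
22 | 2-(trimethylsilyl)ethyl (3R)-5-[(1S,4S,5R)-4-(2,2-dimethoxypropyl)-2,4,6,6-tetramethylbicyclo[3.1.1]hept-2-en-3-yl]-3-methylpentanoate | COC(C)(OC)C[C@]1(C)C(CC[C@@H](C)CC(=O)OCC[Si](C)(C)C)=C(C)[C@H]2C[C@@H]1C2(C)C | intermediate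
23 | 2-methoxyallyl enol ether of 22 (C2 ketal converted to the terminal methyl enol ether) | C=C(OC)C[C@]1(C)C(CC[C@@H](C)CC(=O)OCC[Si](C)(C)C)=C(C)[C@H]2C[C@@H]1C2(C)C | intermediate (not isolated)
24 | 2-(trimethylsilyl)ethyl (5R,9R,10S,13R)-2-oxolabd-7-en-15-oate (cis-fused; H5, H9 and the C10 methyl on one face) | O=C1CC(C)(C)[C@H]2CC=C(C)[C@@H](CC[C@@H](C)CC(=O)OCC[Si](C)(C)C)[C@@]2(C)C1 | intermediate
25 | 2-(trimethylsilyl)ethyl (2S,5R,9R,10S,13R)-2-hydroxylabd-7-en-15-oate | O[C@H]1CC(C)(C)[C@H]2CC=C(C)[C@@H](CC[C@@H](C)CC(=O)OCC[Si](C)(C)C)[C@@]2(C)C1 | intermediate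
26 | 2-(trimethylsilyl)ethyl (2S,5R,9R,10S,13R)-2-{[(2S,3R)-2-hydroxy-2-methyl-3-{[(2Z)-2-methylbut-2-enoyl]oxy}butanoyl]oxy}labd-7-en-15-oate | C/C=C(/C)C(=O)O[C@H](C)[C@](C)(O)C(=O)O[C@H]1CC(C)(C)[C@H]2CC=C(C)[C@@H](CC[C@@H](C)CC(=O)OCC[Si](C)(C)C)[C@@]2(C)C1 | intermediate
27 | CNP0253965.1, (2S,5R,9R,10S,13R)-2-{[(2S,3R)-2-hydroxy-2-methyl-3-{[(2Z)-2-methylbut-2-enoyl]oxy}butanoyl]oxy}labd-7-en-15-oic acid | C/C=C(/C)C(=O)O[C@H](C)[C@](C)(O)C(=O)O[C@H]1CC(C)(C)[C@H]2CC=C(C)[C@@H](CC[C@@H](C)CC(=O)O)[C@@]2(C)C1 | target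

**Step count and risks**
Total: 18 steps. Longest linear sequence: 10 steps, from (R)-citronellic acid (steps 1–3, then 12–18); it is 9 steps from verbenone (steps 10–18) and 8 from butanediol.

Most likely to fail:

Step 15 (the proposed new cascade). The pinanyl-type cation may instead undergo Wagner–Meerwein ring expansion to bornyl- or fenchyl-type skeletons, lose a proton to an isopropenyl diene, or the new C7=C8 bond may migrate under acid. The fallback is stepwise and uses known reaction types; it sets out from 22 and returns at 24. Aqueous acid (ClCH2CO2H/H2O, the α-pinene to α-terpineol hydration) opens the cyclobutane and hydrolyses the ketal to the ring-opened hydroxy ketone F3, in which C9–H is set by the same protonation anti to the bridge. HCl in CH2Cl2 at 0 °C converts the tertiary alcohol into the tertiary chloride F4. LiN(iPr)2/TMSCl at −78 °C gives the kinetic silyl enol ether F5. TiCl4 in CH2Cl2 at −78 °C then closes ring A by α-tert-alkylation of the silyl enol ether with the tertiary chloride, giving 24.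

Step 13 (conjugate methylation of a tetrasubstituted, α-alkylated enone). The addition may stall or go 1,2. The fallback installs the methyl before the side chain; it sets out from 17 (and acid 3), returns at 21, and bypasses steps 11–13. Acid 3 is converted by photochemical iododecarboxylation (PhI(OAc)2, I2, hν) into 2-(trimethylsilyl)ethyl (3S)-5-iodo-3-methylpentanoate F1. Me2CuLi adds readily to the trisubstituted enone 17 (anti to the bridge), and the regiospecific enolate is alkylated with F1 in THF/DMPU to give the ketone F2. Its C9 configuration is immaterial because C9 becomes sp2 again. KN(SiMe3)2, which can enolise only toward C9, followed by PhNTf2 gives 21.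

Step 16 (configuration at C2). If SmI2/H2O gives epimer mixtures, the fallback uses the kinetic epimer and inverts it during esterification; it sets out from 24 and returns at 26. NaBH4 in MeOH at −20 °C gives the axial 2β-alcohol F6. Tf2O/pyridine gives the 2β-triflate F7. Displacement with the caesium salt of 14 (Cs2CO3, 18-crown-6, toluene) proceeds with inversion to give 26 directly.

**Further compounds**
F1 | step 13 | 2-(trimethylsilyl)ethyl (3S)-5-iodo-3-methylpentanoate | C[C@H](CCI)CC(=O)OCC[Si](C)(C)C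
F2 | step 13 | 2-(trimethylsilyl)ethyl (3R)-5-[(1S,3R,4S,5R)-4-(2,2-dimethoxypropyl)-4,6,6-trimethyl-2-oxobicyclo[3.1.1]heptan-3-yl]-3-methylpentanoate (side chain anti to the CMe2 bridge) | COC(C)(OC)C[C@]1(C)[C@@H](CC[C@@H](C)CC(=O)OCC[Si](C)(C)C)C(=O)[C@H]2C[C@@H]1C2(C)C
F3 | step 15 | ring-opened hydroxy ketone: ring B cyclohexene carrying the C10 methyl and acetonyl groups and a 2-hydroxypropan-2-yl group on C5, configuration at C5, C9, C10 and C13 as in 24 | CC(=O)C[C@@]1(C)[C@@H](C(C)(C)O)CC=C(C)[C@H]1CC[C@@H](C)CC(=O)OCC[Si](C)(C)C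
F4 | step 15 | corresponding tertiary chloride (2-chloropropan-2-yl on C5) | CC(=O)C[C@@]1(C)[C@@H](C(C)(C)Cl)CC=C(C)[C@H]1CC[C@@H](C)CC(=O)OCC[Si](C)(C)C
F5 | step 15 | kinetic trimethylsilyl enol ether of F4 (terminal enol ether of the acetonyl group) | C=C(O[Si](C)(C)C)C[C@@]1(C)[C@@H](C(C)(C)Cl)CC=C(C)[C@H]1CC[C@@H](C)CC(=O)OCC[Si](C)(C)C
F6 | step 16 | 2-(trimethylsilyl)ethyl (2R,5R,9R,10S,13R)-2-hydroxylabd-7-en-15-oate (axial 2β-alcohol) | O[C@@H]1CC(C)(C)[C@H]2CC=C(C)[C@@H](CC[C@@H](C)CC(=O)OCC[Si](C)(C)C)[C@@]2(C)C1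
F7 | step 16 | 2β-trifluoromethanesulfonate of F6 | O=S(=O)(O[C@@H]1CC(C)(C)[C@H]2CC=C(C)[C@@H](CC[C@@H](C)CC(=O)OCC[Si](C)(C)C)[C@@]2(C)C1)C(F)(F)F
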